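## Structural features

Pilosanol N is a diarylmethane: C8 of ring A of a (2R,3S)-flavan-3-ol (the (+)-catechin skeleton, with resorcinol-type ring A, dihydropyran ring C and catechol ring B) is joined through one CH2 to D1 of a fully substituted acetophenone ring D. The only stereocentres are the neighbouring C2 (benzylic ether carbon bearing ring B) and C3 (secondary alcohol), trans across ring C, so the stereochemical task is to preserve them, not to create them. Ring D carries in sequence D1 CH2, D2 OH, D3 acetyl, D4 OCH3, D5 CH3 and D6 OH: three alternating oxygens of which only the middle one is methylated, flanked by two different carbon substituents. Telling these three oxygens and the D3 and D5 positions apart by substitution chemistry on a phloroglucinol is the real difficulty, more than the bridge or the flavan. The fragile elements are: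
- the oxidisable catechol and phloroglucinol rings;
- the C2–O1 benzylic ether, which can open and epimerise C2 under strong base while the 4'-OH is free, or under strong acid;
- the electron-rich diarylmethane bridge, which can fragment under acid;
- the free C6 position of ring A, a second strong carbon nucleophile;
- the aryl ketone under reducing conditions.

The key step exploits two mappings: D4(OCH3)–D5(CH3) is the carbon pair of 1-methoxypropyne, and D6–D1(CH2)–D2(O)–D3(H) is the four-carbon ring of a 3-alkoxy-4-alkylcyclobutenone. One thermal cascade therefore forms D3–D4, D5–D6 and D1–D6 with the substitution pattern dictated by the two components. The D3 hydrogen left by the cascade is then the only open position of ring D, ortho to the D2 oxygen, where the acetyl is placed last.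

## Logic of the disconnections

**22 from 21.** The five benzyl C–O bonds and the C6–Br bond are cut together. Benzyl ethers keep every phenol and the 3-hydroxyl inert through organometallic, ketene and Lewis-acid steps. The bromine blocks C6 of ring A until the end and leaves in the same hydrogenolysis at no cost in steps. The forward step must spare the chelated aryl ketone and the C2–O1 benzylic ether.

**21 from 19 (through 20).** The D3–acyl bond is cut. D3 is the only unsubstituted carbon of ring D, ortho to the D2 hydroxyl, and C6 of ring A is occupied by bromine, so a Friedel–Crafts acetylation has one site. The forward step needs a Lewis acid mild enough for five benzyl ethers and the bridge.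

**19 from 18.** The D2 O–C(CH3)3 bond is cut. The tert-butyl group is what the ynol ether component brings. Its removal frees the hydroxyl that directs and stabilises the acetylation. The forward step must dispose of the tert-butyl cation without alkylating the arenes.

**18 from 10 and 13.** Ring D is taken apart at D5–D6, D3–D4 and D1–D6. This reduces a hexasubstituted benzene to a four-membered ring and a three-carbon alkyne whose substituents already sit in the right order. The forward step demands a clean thermal cascade and the correct orientation of the alkyne in the [2+2] event.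

**13 from 11.** The methyl–alkyne bond and the triple bond are cut back to a chloroacetal. The volatile ynol ether is thus made in one operation by double elimination and methylation of the acetylide.

**10 from 7 (through 8 and 9).** The two cyclobutenone bonds formed by a ketene–ynol ether [2+2] are cut. This leaves a propanoic acid on C8 and a tert-butyl ynol ether reagent. The forward step requires the monosubstituted ketene 9 to be trapped faster than it dimerises.

**7 from 6 from 5.** Ester hydrolysis and the C6–Br bond are undone. Bromination is placed after the cross-coupling, so that only one carbon–bromine bond is present when palladium is used, and before any acid chloride, cation or acylium chemistry.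

**5 from 4.** The C8–CH2 bond is cut. A single sp2–sp3 cross-coupling with a three-carbon ester homoenolate replaces a formylation, olefination and conjugate-reduction sequence. It demands oxidative addition into a hindered, electron-rich aryl bromide.

**4 from 3 from 2 from 1.** The C8–Br bond and the benzyl ethers are removed back to the natural flavan-3-ol, which supplies rings A, B and C and both stereocentres. Benzylation is split so that strong base is used only after the 4'-oxygen is capped. Bromination relies on the known preference of benzylated catechins for C8.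

## Other disconnections considered

**Alternative 1:** Ring A is cut at C7–C8, C4a–C8a and C6–C7, so that rings A and C arise together.
- Forward key step: a diazo ketone A2 carries a 2-benzyloxyvinyl ketone at one end and, at the other, an ynol ether whose oxygen is the future O1 and whose alkyne bears the complete ring D. Wolff rearrangement gives a vinylketene. Intramolecular [2+2] onto the ynol ether, 4π opening and 6π closure would then give the C7 phenol A1, whose isopropenyl group is a latent acetyl.
- In favour: two rings and three C–C bonds in one operation; the C8 attachment of the bridge is fixed by construction; no electrophilic acetylation is ever run next to a flavan. On that last point it is better than the chosen plan.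
- Against: C2 and C3 must be made by asymmetric synthesis, although 1 supplies them. The ynol ether sits on a secondary benzylic carbon with a β-hydrogen and is prone to retro-ene or sigmatropic loss below the temperature of the cascade. Ring D, the real problem, still has to be built separately with its full pattern. The isopropenyl group must later be cleaved oxidatively in the presence of very electron-rich arenes.
- Comparison: mechanistically it is the same pericyclic family and equal in regiochemical logic. Structurally it spends its key step on the ring that nature provides, not on ring D. In step economy it is clearly longer.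

**Alternative 2:** Ring C is cut at C4–C4a.
- Forward key step: acid activation of the terminal epoxide in aryl ether A4 lets C4a attack the CH2 terminus in a 6-endo Friedel–Crafts opening. This would give A3 with the 3-hydroxyl free and C2 and C3 carried over from the epoxy ether.
- In favour: a convergent late closure; no protection of the 3-hydroxyl; stereocentres from reagent-controlled epoxidation, so either enantiomer is equally accessible. On that point it is better than the chosen plan, which is tied to the natural series.
- Against: a 5-exo opening at C3 to a dihydrobenzofuran competes. The doubly activated C2–O bond can ionise under the same acid and lose its configuration. The aryl ether has to be formed on a secondary benzylic carbon with a di-ortho-substituted phenol. The hexasubstituted ring D with its acetyl must already exist, so the central regiochemical problem is only moved elsewhere.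
- Comparison: it is equal in convergence. Mechanistically it relies on a cationic closure with two selectivity questions, where the chosen cascade has one question that is answered by alkyne polarisation. It is longer, because 1 cannot be used.

**Alternative 3:** Ring D is cut at D2–D3.
- Forward key step: the open chain A6 is a methyl ester at D2, a ketone at D6, a methyl enol ether at D4–D5 and a methyl ketone beyond D3. Base converts it into its extended enolate, and Claisen attack of D3 on the ester followed by aromatisation would give A5.
- In favour: acetyl and methoxyl arrive in place, basic conditions spare benzyl ethers and the acid-sensitive bridge, and only hydrogenolysis remains. In post-key-step economy it is better than the chosen plan (one step against three), and it needs no blocking group on C6.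
- Against: the most acidic proton of A6 is at D1, between ester and ketone, so the reacting D3 enolate must come from a dianion. O-cyclisation to a pyranone, retro-Claisen cleavage and loss or migration of the enol ether all compete. A regiodefined synthesis of A6 on the catechin is not obviously shorter than steps 4 to 9.
- Comparison: both plans build ring D on the intact flavan and are equal in that respect. The alternative is equilibrium-controlled ionic chemistry with several possible cyclisation modes, whereas the chosen cascade is irreversible and its regiochemistry is set by the components. Overall step count would be similar, with the risk concentrated in the making and folding of A6.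

Key step: step 9

Remark: tert-butoxyethyne and (3-ethoxy-3-oxopropyl)zinc bromide (THF solution) are taken as purchasable reagents. A bromine atom is carried on C6 of ring A from 6 to 21 as a spectator blocking group; it changes neither the bonds formed nor the carbon skeletons of 10 and 18.

## Route

Step 1
Reactants: 1 (+)-catechin
Product: 2 5,7,3',4'-tetra-O-benzyl-(+)-catechin
Conditions: BnBr (4.4 equiv), K2CO3, DMF, −10 °C → rt
Reagents that add atoms: benzyl bromide, BrCc1ccccc1
Why: Williamson etherification; the weak base ionises only the four phenols, so the 3-hydroxyl stays free and the base-sensitive C2 centre is never exposed to strong base while the 4'-oxygen is uncapped; crystallisation should remove C-benzylated by-products.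

Step 2
Reactants: 2 5,7,3',4'-tetra-O-benzyl-(+)-catechin
Product: 3 3,5,7,3',4'-penta-O-benzyl-(+)-catechin
Conditions: NaH, BnBr, Bu4NI (cat.), THF/DMF, 0 °C → rt
Reagents that add atoms: benzyl bromide, BrCc1ccccc1
Why: Williamson etherification of the secondary alkoxide; with all phenols capped, the quinone-methide pathway that would open ring C is closed, so C2 and C3 are untouched.

Step 3
Reactants: 3 3,5,7,3',4'-penta-O-benzyl-(+)-catechin
Product: 4 8-bromo-3,5,7,3',4'-penta-O-benzyl-(+)-catechin
Conditions: NBS (1.0 equiv), CH2Cl2, −78 → 0 °C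
Reagents that add atoms: N-bromosuccinimide, O=C1CCC(=O)N1Br
Why: Electrophilic aromatic bromination of the phloroglucinol-type ring A; C8, between the pyran oxygen and one benzyloxy group, is the more accessible and more nucleophilic site than C6 between two benzyloxy groups, the established regiochemistry for benzylated catechins.

Step 4
Reactants: 4 8-bromo-3,5,7,3',4'-penta-O-benzyl-(+)-catechin
Product: 5 ethyl 3-(3,5,7,3',4'-penta-O-benzylcatechin-8-yl)propanoate
Conditions: BrZnCH2CH2CO2Et (1.8 equiv), Pd(OAc)2 (3 mol %), SPhos (6 mol %), THF, 50 °C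
Reagents that add atoms: (3-ethoxy-3-oxopropyl)zinc bromide, CCOC(=O)CC[Zn]Br
Why: Negishi sp2–sp3 cross-coupling; the bulky electron-rich biarylphosphine lets zerovalent palladium insert into the hindered C8–Br bond and makes reductive elimination faster than β-hydride elimination from the homoenolate, while the organozinc tolerates the ester and the benzyl ethers.

Step 5
Reactants: 5 ethyl 3-(3,5,7,3',4'-penta-O-benzylcatechin-8-yl)propanoate
Product: 6 ethyl 3-(6-bromo-3,5,7,3',4'-penta-O-benzylcatechin-8-yl)propanoate
Conditions: NBS (1.05 equiv), CH2Cl2, 0 °C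
Reagents that add atoms: N-bromosuccinimide, O=C1CCC(=O)N1Br
Why: Electrophilic aromatic bromination at C6, the only free position of the trioxygenated ring A and far more activated than any position of the dibenzyloxyphenyl ring B; the bromine then shields C6 from formylation, alkylation and acylation in steps 7, 10 and 11.

Step 6
Reactants: 6 ethyl 3-(6-bromo-3,5,7,3',4'-penta-O-benzylcatechin-8-yl)propanoate
Product: 7 3-(6-bromo-3,5,7,3',4'-penta-O-benzylcatechin-8-yl)propanoic acid
Conditions: LiOH·H2O, THF/MeOH/H2O, 40 °C; then 1 M HCl to pH 3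
Reagents that add atoms: lithium hydroxide, [Li+].[OH-]
Why: Ester saponification; benzyl ethers, the aryl bromide and the fully etherified flavan are stable to aqueous hydroxide.

Step 7
Reactants: 7 3-(6-bromo-3,5,7,3',4'-penta-O-benzylcatechin-8-yl)propanoic acid
Product: 10 4-[(6-bromo-3,5,7,3',4'-penta-O-benzylcatechin-8-yl)methyl]-3-tert-butoxycyclobut-2-en-1-one, via acid chloride 8 (not isolated), via ketene 9 (not isolated)
Conditions: (COCl)2, DMF (cat.), CH2Cl2, 0 °C → rt, evaporate; then tert-butoxyethyne (4 equiv), Et3N (1.3 equiv, slow addition), CH2Cl2, 0 °C → rt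
Reagents that add atoms: tert-butoxyethyne, C#COC(C)(C)C
Why: Dehydrochlorination of 8 gives aldoketene 9, which is trapped in a thermal ketene–ynol ether [2+2] cycloaddition in which the nucleophilic CH carbon of the alkyne bonds to the ketene carbonyl carbon, giving the 3-alkoxy-4-alkyl regiochemistry. Both positions ortho to C8 are substituted, so 8 cannot close to an indanone, and slow base addition into excess alkyne disfavours dimerisation of 9. C4 forms as a mixture of epimers, which is without consequence because this centre becomes aromatic carbon D1.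

Step 8
Reactants: 11 chloroacetaldehyde dimethyl acetal
Product: 13 1-methoxypropyne, via sodium methoxyethynide 12 (not isolated)
Conditions: NaNH2 (3.1 equiv), liquid NH3, −33 °C; then MeI (1.0 equiv), −33 °C; distillation
Reagents that add atoms: iodomethane, CI
Why: Twofold base-induced elimination (loss of methanol, then of HCl) gives methoxyethyne, which the third equivalent of amide deprotonates to 12; C-alkylation of this acetylide with iodomethane in liquid ammonia is the standard entry to 1-alkoxy-1-alkynes.

Step 9
Reactants: 10 4-[(6-bromo-3,5,7,3',4'-penta-O-benzylcatechin-8-yl)methyl]-3-tert-butoxycyclobut-2-en-1-one; 13 1-methoxypropyne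
Product: 18 6-bromo-3,5,7,3',4'-penta-O-benzyl-8-[(2-tert-butoxy-6-hydroxy-4-methoxy-5-methylphenyl)methyl]catechin, via vinylketene 14 (not isolated), via alkenylcyclobutenone 15 (not isolated), via dienylketene 16 (not isolated), via cyclohexadienone 17 (not isolated)
Conditions: 13 (3 equiv), PhMe, sealed tube, 80 → 110 °C
Reagents that add atoms: none
Why: This is a Danheiser benzannulation, the known thermal union of a cyclobutenone with an alkoxyalkyne to a resorcinol monoether. Heating opens 10 by conrotatory 4π cleavage of its C1–C4 bond, the bulky CH2Ar group turning outward, to give vinylketene 14. 14 adds to 13 in a ketene–alkyne [2+2] in which the methyl-bearing, nucleophilic alkyne carbon bonds to the ketene carbonyl carbon (D5–D6) and the methoxy-bearing carbon to the ketene α-carbon (D3–D4), giving 15. A second 4π opening converts 15 into dienylketene 16. Ring D is closed by disrotatory 6π electrocyclisation of 16 (D1–D6), and tautomerisation of dienone 17 to phenol 18 makes the sequence irreversible. No stereocentre is created: the C4 centre of 10 and the sp3 centres of 15 and 17 end as aromatic carbons, and C2 and C3 are spectators under neutral thermal conditions. The selectivity needed is the orientation of the [2+2] step, fixed by the oxygen-induced polarisation of 13, which puts the methoxyl meta to the new hydroxyl and next to the methyl, at D4. Chemoselectivity is expected because benzyl ethers, aryl bromide and aryl tert-butyl ether have no thermal pathway at this temperature, and excess 13 keeps 14 from dimerising or acylating the product phenol.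

Step 10
Reactants: 18 6-bromo-3,5,7,3',4'-penta-O-benzyl-8-[(2-tert-butoxy-6-hydroxy-4-methoxy-5-methylphenyl)methyl]catechin
Product: 19 6-bromo-3,5,7,3',4'-penta-O-benzyl-8-[(2,6-dihydroxy-4-methoxy-3-methylphenyl)methyl]catechin
Conditions: CF3CO2H/CH2Cl2 (1:9), anisole (5 equiv), 0 °C
Reagents that add atoms: none
Why: Acidolysis of an aryl tert-butyl ether; the electron-rich ring makes ionisation fast at 0 °C in dilute acid, where benzyl ethers and the flavan are stable. Anisole captures the tert-butyl cation, C6 is blocked by bromine and D3 is flanked on both sides, so C-tert-butylation of the substrate is disfavoured.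

Step 11
Reactants: 19 6-bromo-3,5,7,3',4'-penta-O-benzyl-8-[(2,6-dihydroxy-4-methoxy-3-methylphenyl)methyl]catechin
Product: 21 8-[(3-acetyl-2,6-dihydroxy-4-methoxy-5-methylphenyl)methyl]-6-bromo-3,5,7,3',4'-penta-O-benzylcatechin, via difluoroboron chelate 20 (not isolated)
Conditions: Ac2O (1.3 equiv), BF3·OEt2 (3 equiv), CH2Cl2, 0 °C → rt; then aq. NaOAc, MeOH, 50 °C
Reagents that add atoms: acetic anhydride, CC(=O)OC(C)=O
Why: Friedel–Crafts C-acetylation (direct, or by O-acetylation and Fries shift) at D3, the only unsubstituted carbon of the free resorcinol ring and ortho to the D2 hydroxyl. The six-membered difluoroboron chelate 20 is the thermodynamic sink and deactivates the ring against further reaction. C6 of ring A is blocked and ring B is a much weaker nucleophile; the aqueous acetate work-up hydrolyses the B–O bonds.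

Step 12
Reactants: 21 8-[(3-acetyl-2,6-dihydroxy-4-methoxy-5-methylphenyl)methyl]-6-bromo-3,5,7,3',4'-penta-O-benzylcatechin
Product: 22 pilosanol N
Conditions: H2 (1 atm), Pd(OH)2/C, NaOAc, THF/MeOH, rt
Reagents that add atoms: none
Why: Catalytic hydrogenolysis removes the five benzyl ethers and the aryl bromide in one operation, with acetate taking up the HBr. The hydrogen-bonded, doubly ortho-substituted aryl ketone and the C2–O1 benzylic ether are expected to survive under neutral conditions at one atmosphere, as is usual in deprotection of benzylated catechins and acylphloroglucinols; C2 and C3 are not touched.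

## Compound list

1 | (+)-catechin, (2R,3S)-2-(3,4-dihydroxyphenyl)chromane-3,5,7-triol | O[C@H]1Cc2c(O)cc(O)cc2O[C@@H]1c1ccc(O)c(O)c1 | starting material
2 | 5,7,3',4'-tetra-O-benzyl-(+)-catechin (3-OH free) | c1c(OCc2ccccc2)cc(OCc2ccccc2)c3c1O[C@H](c4ccc(OCc2ccccc2)c(OCc2ccccc2)c4)[C@@H](O)C3 | intermediate
3 | 3,5,7,3',4'-penta-O-benzyl-(+)-catechin | c1c(OCc2ccccc2)cc(OCc2ccccc2)c3c1O[C@H](c4ccc(OCc2ccccc2)c(OCc2ccccc2)c4)[C@@H](OCc2ccccc2)C3 | intermediate
4 | 8-bromo-3,5,7,3',4'-penta-O-benzyl-(+)-catechin | Brc1c(OCc2ccccc2)cc(OCc2ccccc2)c3c1O[C@H](c4ccc(OCc2ccccc2)c(OCc2ccccc2)c4)[C@@H](OCc2ccccc2)C3 | intermediate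
5 | ethyl 3-(3,5,7,3',4'-penta-O-benzylcatechin-8-yl)propanoate | CCOC(=O)CCc1c(OCc2ccccc2)cc(OCc2ccccc2)c3c1O[C@H](c4ccc(OCc2ccccc2)c(OCc2ccccc2)c4)[C@@H](OCc2ccccc2)C3 | intermediate
6 | ethyl 3-(6-bromo-3,5,7,3',4'-penta-O-benzylcatechin-8-yl)propanoate | CCOC(=O)CCc1c(OCc2ccccc2)c(Br)c(OCc2ccccc2)c3c1O[C@H](c4ccc(OCc2ccccc2)c(OCc2ccccc2)c4)[C@@H](OCc2ccccc2)C3 | intermediate
7 | 3-(6-bromo-3,5,7,3',4'-penta-O-benzylcatechin-8-yl)propanoic acid | OC(=O)CCc1c(OCc2ccccc2)c(Br)c(OCc2ccccc2)c3c1O[C@H](c4ccc(OCc2ccccc2)c(OCc2ccccc2)c4)[C@@H](OCc2ccccc2)C3 | intermediate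
8 | 3-(6-bromo-3,5,7,3',4'-penta-O-benzylcatechin-8-yl)propanoyl chloride | ClC(=O)CCc1c(OCc2ccccc2)c(Br)c(OCc2ccccc2)c3c1O[C@H](c4ccc(OCc2ccccc2)c(OCc2ccccc2)c4)[C@@H](OCc2ccccc2)C3 | intermediate (not isolated)
9 | 3-(6-bromo-3,5,7,3',4'-penta-O-benzylcatechin-8-yl)prop-1-en-1-one (aldoketene) | O=C=CCc1c(OCc2ccccc2)c(Br)c(OCc2ccccc2)c3c1O[C@H](c4ccc(OCc2ccccc2)c(OCc2ccccc2)c4)[C@@H](OCc2ccccc2)C3 | intermediate (not isolated)
10 | 4-[(6-bromo-3,5,7,3',4'-penta-O-benzylcatechin-8-yl)methyl]-3-tert-butoxycyclobut-2-en-1-one (both C4 epimers) | O=C5C=C(OC(C)(C)C)C5Cc1c(OCc2ccccc2)c(Br)c(OCc2ccccc2)c3c1O[C@H](c4ccc(OCc2ccccc2)c(OCc2ccccc2)c4)[C@@H](OCc2ccccc2)C3 | intermediate (precursor of the key step)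
11 | chloroacetaldehyde dimethyl acetal (2-chloro-1,1-dimethoxyethane) | COC(CCl)OC | starting material
12 | sodium methoxyethynide | [Na+].[C-]#COC | intermediate (not isolated)
13 | 1-methoxypropyne | CC#COC | intermediate
14 | vinylketene: 3-tert-butoxy-5-(6-bromo-penta-O-benzylcatechin-8-yl)penta-1,3-dien-1-one | O=C=C/C(OC(C)(C)C)=C/Cc1c(OCc2ccccc2)c(Br)c(OCc2ccccc2)c3c1O[C@H](c4ccc(OCc2ccccc2)c(OCc2ccccc2)c4)[C@@H](OCc2ccccc2)C3 | intermediate (not isolated)
15 | 4-[1-tert-butoxy-3-(6-bromo-penta-O-benzylcatechin-8-yl)prop-1-enyl]-3-methoxy-2-methylcyclobut-2-en-1-one | O=C5C(C)=C(OC)C5/C(OC(C)(C)C)=C/Cc1c(OCc2ccccc2)c(Br)c(OCc2ccccc2)c3c1O[C@H](c4ccc(OCc2ccccc2)c(OCc2ccccc2)c4)[C@@H](OCc2ccccc2)C3 | intermediate (not isolated)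
16 | dienylketene: 5-tert-butoxy-3-methoxy-2-methyl-7-(6-bromo-penta-O-benzylcatechin-8-yl)hepta-1,3,5-trien-1-one | O=C=C(C)/C(OC)=C\C(OC(C)(C)C)=C\Cc1c(OCc2ccccc2)c(Br)c(OCc2ccccc2)c3c1O[C@H](c4ccc(OCc2ccccc2)c(OCc2ccccc2)c4)[C@@H](OCc2ccccc2)C3 | intermediate (not isolated)
17 | 6-[(6-bromo-penta-O-benzylcatechin-8-yl)methyl]-5-tert-butoxy-3-methoxy-2-methylcyclohexa-2,4-dien-1-one | O=C5C(C)=C(OC)C=C(OC(C)(C)C)C5Cc1c(OCc2ccccc2)c(Br)c(OCc2ccccc2)c3c1O[C@H](c4ccc(OCc2ccccc2)c(OCc2ccccc2)c4)[C@@H](OCc2ccccc2)C3 | intermediate (not isolated)
18 | 6-bromo-3,5,7,3',4'-penta-O-benzyl-8-[(2-tert-butoxy-6-hydroxy-4-methoxy-5-methylphenyl)methyl]catechin | COc5cc(OC(C)(C)C)c(Cc1c(OCc2ccccc2)c(Br)c(OCc2ccccc2)c3c1O[C@H](c4ccc(OCc2ccccc2)c(OCc2ccccc2)c4)[C@@H](OCc2ccccc2)C3)c(O)c5C | intermediate (product of the key step)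
19 | 6-bromo-3,5,7,3',4'-penta-O-benzyl-8-[(2,6-dihydroxy-4-methoxy-3-methylphenyl)methyl]catechin | COc5cc(O)c(Cc1c(OCc2ccccc2)c(Br)c(OCc2ccccc2)c3c1O[C@H](c4ccc(OCc2ccccc2)c(OCc2ccccc2)c4)[C@@H](OCc2ccccc2)C3)c(O)c5C | intermediate
20 | difluoroboron chelate of 21 (boron bridging the D2 oxygen and the acetyl oxygen) | COc5c(C)c(O)c(Cc1c(OCc2ccccc2)c(Br)c(OCc2ccccc2)c3c1O[C@H](c4ccc(OCc2ccccc2)c(OCc2ccccc2)c4)[C@@H](OCc2ccccc2)C3)c6O[B-](F)(F)[O+]=C(C)c56 | intermediate (not isolated)
21 | 8-[(3-acetyl-2,6-dihydroxy-4-methoxy-5-methylphenyl)methyl]-6-bromo-3,5,7,3',4'-penta-O-benzylcatechin | COc5c(C)c(O)c(Cc1c(OCc2ccccc2)c(Br)c(OCc2ccccc2)c3c1O[C@H](c4ccc(OCc2ccccc2)c(OCc2ccccc2)c4)[C@@H](OCc2ccccc2)C3)c(O)c5C(C)=O | intermediate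
22 | pilosanol N, 8-[(3-acetyl-2,6-dihydroxy-4-methoxy-5-methylphenyl)methyl]-(+)-catechin, (2R,3S) | COc1c(C)c(O)c(Cc2c(O)cc(O)c3c2O[C@H](c2ccc(O)c(O)c2)[C@@H](O)C3)c(O)c1C(C)=O | target

## Step count and least certain steps

Total step count: 12. Longest linear sequence: 11 steps (steps 1 to 7 and 9 to 12, from 1 to 22); step 8 is a one-step side branch.

**Step 9 (key step).** The 3-alkoxycyclobutenone is a vinylogous ester and may open to the vinylketene only slowly at 110 °C. Forcing the temperature would invite thermal loss of isobutene from the tert-butyl enol ether, oligomerisation of the ynol ether and acylation of the product phenol by unreacted ketene.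

Fallback (a convergent Friedel–Crafts route that builds ring D away from the flavan; it sets out from 4 and returns at 22):
- Bromine–lithium exchange on 4 (n-BuLi, THF, −78 °C) and quenching with paraformaldehyde should give 8-(hydroxymethyl)-3,5,7,3',4'-penta-O-benzylcatechin F1.
- Separately, commercial 1-(2,4,6-trihydroxy-3-methylphenyl)ethanone is benzylated on its 4- and 6-hydroxyls (BnBr, K2CO3, acetone), the hydroxyl between acetyl and methyl being the most hindered and staying chelated. This gives 1-[4,6-bis(benzyloxy)-2-hydroxy-3-methylphenyl]ethanone F2.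
- F2 is methylated (MeI, K2CO3, DMF, 60 °C) to 1-[4,6-bis(benzyloxy)-2-methoxy-3-methylphenyl]ethanone F3.
- F3 is hydrogenolysed (H2, Pd/C, EtOAc) to 1-(4,6-dihydroxy-2-methoxy-3-methylphenyl)ethanone F4, whose only free ring carbon is D1.
- Acid-catalysed Friedel–Crafts benzylation of excess F4 with F1 (Sc(OTf)3 cat., CH2Cl2/MeCN, 0 °C) should give penta-O-benzyl pilosanol N F5 (identical with A5).
- F5 is hydrogenolysed under the conditions of step 12 to 22.

**Step 7.** Dimerisation of the monosubstituted ketene may outrun its capture, and the thermally and base-sensitive tert-butyl ynol ether may decompose before it reacts. Either would leave no cyclobutenone. Fallback: the convergent route written out under step 9 (from 4 through F1 to F5 and on to 22) does not pass through 10 and serves here as well; it makes no compound beyond those named there.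

**Step 11.** Under BF3 and anhydride, acetolysis of the aliphatic 3-O-benzyl ether, acid-induced fragmentation of the diarylmethane bridge, or O-acetylation without migration to carbon may compete with C-acetylation. Fallback (halogenation and cross-coupling under neutral conditions; from 19, returning at 21):
- Iodination of the free resorcinol ring with N-iodosuccinimide (CH2Cl2/MeCN, −20 °C) should give the D3 iodide, 6-bromo-penta-O-benzyl-8-[(2,6-dihydroxy-3-iodo-4-methoxy-5-methylphenyl)methyl]catechin F6.
- Stille coupling with tributyl(1-ethoxyvinyl)stannane (Pd(PPh3)4, toluene, 90 °C) is expected to react at the C–I bond in preference to the more hindered C–Br bond. It gives the 1-ethoxyvinyl compound, 6-bromo-penta-O-benzyl-8-{[3-(1-ethoxyvinyl)-2,6-dihydroxy-4-methoxy-5-methylphenyl]methyl}catechin F7.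
- Hydrolysis of F7 with 1 M HCl in THF gives 21.

**Step 4.** Slow oxidative addition into the di-ortho-oxygenated, electron-rich C8–Br bond may allow protodebromination, or β-hydride elimination from the alkylpalladium intermediate may take over. Fallback (organolithium chemistry without palladium; from 4, returning at 5):
- Bromine–lithium exchange (n-BuLi, THF, −78 °C) and formylation with DMF should give 8-formyl-3,5,7,3',4'-penta-O-benzylcatechin F8.
- Wittig olefination with Ph3P=CHCO2Et (toluene, 80 °C) gives ethyl (E)-3-(penta-O-benzylcatechin-8-yl)acrylate F9.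
- Conjugate reduction (NaBH4, NiCl2·6H2O, THF/MeOH, 0 °C), which spares benzyl ethers, gives 5.

## Further compounds

F1 | step 9 | 8-(hydroxymethyl)-3,5,7,3',4'-penta-O-benzylcatechin | OCc1c(OCc2ccccc2)cc(OCc2ccccc2)c3c1O[C@H](c4ccc(OCc2ccccc2)c(OCc2ccccc2)c4)[C@@H](OCc2ccccc2)C3
F2 | step 9 | 1-[4,6-bis(benzyloxy)-2-hydroxy-3-methylphenyl]ethanone | CC(=O)c1c(OCc2ccccc2)cc(OCc2ccccc2)c(C)c1O
F3 | step 9 | 1-[4,6-bis(benzyloxy)-2-methoxy-3-methylphenyl]ethanone | CC(=O)c1c(OCc2ccccc2)cc(OCc2ccccc2)c(C)c1OC
F4 | step 9 | 1-(4,6-dihydroxy-2-methoxy-3-methylphenyl)ethanone | CC(=O)c1c(O)cc(O)c(C)c1OC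
F5 | step 9 | penta-O-benzyl pilosanol N | COc5c(C)c(O)c(Cc1c(OCc2ccccc2)cc(OCc2ccccc2)c3c1O[C@H](c4ccc(OCc2ccccc2)c(OCc2ccccc2)c4)[C@@H](OCc2ccccc2)C3)c(O)c5C(C)=O
F0 | step 7 | none | none
F6 | step 11 | 6-bromo-3,5,7,3',4'-penta-O-benzyl-8-[(2,6-dihydroxy-3-iodo-4-methoxy-5-methylphenyl)methyl]catechin | COc5c(C)c(O)c(Cc1c(OCc2ccccc2)c(Br)c(OCc2ccccc2)c3c1O[C@H](c4ccc(OCc2ccccc2)c(OCc2ccccc2)c4)[C@@H](OCc2ccccc2)C3)c(O)c5I
F7 | step 11 | 6-bromo-3,5,7,3',4'-penta-O-benzyl-8-{[3-(1-ethoxyvinyl)-2,6-dihydroxy-4-methoxy-5-methylphenyl]methyl}catechin | COc5c(C)c(O)c(Cc1c(OCc2ccccc2)c(Br)c(OCc2ccccc2)c3c1O[C@H](c4ccc(OCc2ccccc2)c(OCc2ccccc2)c4)[C@@H](OCc2ccccc2)C3)c(O)c5C(=C)OCC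
F8 | step 4 | 8-formyl-3,5,7,3',4'-penta-O-benzylcatechin | O=Cc1c(OCc2ccccc2)cc(OCc2ccccc2)c3c1O[C@H](c4ccc(OCc2ccccc2)c(OCc2ccccc2)c4)[C@@H](OCc2ccccc2)C3
F9 | step 4 | ethyl (E)-3-(3,5,7,3',4'-penta-O-benzylcatechin-8-yl)acrylate | CCOC(=O)/C=C/c1c(OCc2ccccc2)cc(OCc2ccccc2)c3c1O[C@H](c4ccc(OCc2ccccc2)c(OCc2ccccc2)c4)[C@@H](OCc2ccccc2)C3
A1 | alternative 1 | 3,5,3',4'-tetra-O-benzyl flavan-3-ol with free C7 hydroxyl and C8 [2,6-bis(benzyloxy)-4-methoxy-5-methyl-3-isopropenylphenyl]methyl group | O(Cc9ccccc9)[C@H]1Cc2c(OCc3ccccc3)cc(O)c(Cc5c(OCc6ccccc6)c(C)c(OC)c(C(C)=C)c5OCc5ccccc5)c2O[C@@H]1c7ccc(OCc8ccccc8)c(OCc8ccccc8)c7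
A2 | alternative 1 | diazo ketone with tethered ynol ether: 2-benzyloxyvinyl ketone, diazo carbon, CH2, CH(OBn), CH(aryl) ether of the ring D propargyl ynol | C=C(OCc1ccccc1)C(=O)C(=[N+]=[N-])C[C@H](OCc1ccccc1)[C@@H](c1ccc(OCc2ccccc2)c(OCc2ccccc2)c1)OC#CCc1c(OCc2ccccc2)c(C)c(OC)c(C(C)=C)c1OCc1ccccc1
A3 | alternative 2 | hexa-O-benzyl pilosanol N with free 3-hydroxyl | O[C@H]1Cc2c(OCc3ccccc3)cc(OCc3ccccc3)c(Cc5c(OCc6ccccc6)c(C)c(OC)c(C(C)=O)c5OCc5ccccc5)c2O[C@@H]1c7ccc(OCc8ccccc8)c(OCc8ccccc8)c7
A4 | alternative 2 | aryl 1-[3,4-bis(benzyloxy)phenyl]-2,3-epoxypropyl ether of the 2-(ring D methyl)-3,5-bis(benzyloxy)phenol | c1c(OCc2ccccc2)cc(OCc2ccccc2)c(Cc2c(OCc3ccccc3)c(C)c(OC)c(C(C)=O)c2OCc2ccccc2)c1O[C@H](c1ccc(OCc2ccccc2)c(OCc2ccccc2)c1)[C@@H]1CO1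
A5 | alternative 3 | penta-O-benzyl pilosanol N with free ring D hydroxyls | COc5c(C)c(O)c(Cc1c(OCc2ccccc2)cc(OCc2ccccc2)c3c1O[C@H](c4ccc(OCc2ccccc2)c(OCc2ccccc2)c4)[C@@H](OCc2ccccc2)C3)c(O)c5C(C)=O
A6 | alternative 3 | methyl 2-[(penta-O-benzylcatechin-8-yl)methyl]-5-methoxy-4-methyl-3,7-dioxooct-4-enoate | COC(=O)C(Cc1c(OCc2ccccc2)cc(OCc2ccccc2)c3c1O[C@H](c4ccc(OCc2ccccc2)c(OCc2ccccc2)c4)[C@@H](OCc2ccccc2)C3)C(=O)C(C)=C(OC)CC(C)=O
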